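**Analysis of the target**

The target is a 2-aryl-4H-chromen-4-one: benzo ring A is fused to the 4-pyranone ring C, which carries the guaiacyl ring B at C2. It has no stereocentre and no stereogenic double bond, so any chirality that appears on the way may be racemic and only has to be erased again. Ring A is oxygenated at C5 (methoxy), C7 (prenyloxy), C8 (methoxy) and C8a (O1) and keeps one hydrogen, at C6; ring C carries a methoxy group at C3 and ring B a free 4'-hydroxyl next to the 3'-methoxy group. The sensitive parts are the prenyl ether (acid-labile, and its alkene tolerates neither dihydroxylation, π-acidic metals nor hydrogenation), the free phenol, the C5 methoxy group peri to the carbonyl (cleaved by chelating Lewis acids) and the pyranone, which strong hydroxide can open at C2. The difficulty is the differentiation of six oxygens: four end as methyl ethers, O7 as the prenyl ether and O4' as the free phenol, so O7 and O4' need different temporary groups and the prenyl group must arrive late. The classical flavonol routes would also demand a carbon substituent at C4a, between two oxygenated carbons of a pentasubstituted benzene. The strategy rests on the fact that C4a is the only hydrogen-bearing carbon ortho to O1 on ring A, the other ortho carbon, C8, carrying methoxy. A three-carbon unit hung on O1 can therefore close ring C only at C4a, so the C4–C4a bond is made last, at the flav-3-ene level, and C3=C4 remains as the handle for the two ring C oxygens.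

**Retrosynthetic reasoning**

From 22 back to 19. The free 4'-hydroxyl of target 22 is masked as the aryl 4-methylbenzenesulfonate 21, whose S–O bond is cut last. The O7–CH2 bond of the prenyl ether is cut next, giving the 7-hydroxyflavone 19 and prenyl bromide 20. These cuts come at the very end because the prenyl alkene would survive none of the earlier oxidation, metal-catalysed or hydrogenation steps. Forward, the alkylation meets a single free phenol, and the sulfonate must then be removed by a base that leaves the allylic ether and the pyranone alone. Phenol 19 comes from its benzyl ether 18 by hydrogenolysis, which the sulfonate survives; this is why the two phenol masks are different.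

From 18 to 17. The O3–CH3 bond is cut. In flavonol 17 the C3 hydroxyl is the only free hydroxyl, so the forward methylation needs no selectivity.

From 17 to 14. Flavonol 17 is the enol tautomer of the chromane-3,4-dione 16, and 16 is the double oxidation product of the 3,4-diol 15. Cutting the two C–O bonds at C3 and C4 of 15 leads to the alkene of flav-3-ene 14. This places both ring C oxygens on a ring that already exists. Forward, a syn-dihydroxylation is followed by an oxidation that must not cleave C3–C4. The three sp3 centres of 15 disappear on tautomerization, so their configuration is of no concern.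

From 14 to 13, the key disconnection. The C4–C4a bond is cut, which opens ring C to the aryl 1-arylpropargyl ether 13. The cut is made here because ring A can then enter as a plain phenol without a carbon substituent. The forward closure needs no regiocontrol on ring A, since C8 is blocked and C6 is out of reach. It has to close in the 6-endo mode without ionizing the benzylic, propargylic C2–O1 bond, which the electron-poor sulfonate on ring B is there to prevent.

From 13 to 8 and 12. The O1–C2 bond is cut to phenol 8 and the racemic propargylic alcohol 12. A dehydrative etherification joins the two halves in one step and avoids a separate activation of the ionizable alcohol.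

From 12 to 9. The C2–C3 bond is cut to aldehyde 10 and ethynylmagnesium bromide 11, and 10 is the sulfonate of vanillin 9. The sulfonate is put on first so that it serves as the phenol mask and as the deactivating group for the key step.

From 8 to 1. Phenol 8 is the monobenzyl ether of the symmetric diol 7, so desymmetrization is a simple mono-alkylation of two equivalent hydroxyls. Diol 7 comes from its bis(methoxymethyl) ether 6, and 6 from phenol 5 by O-methylation. The C–O bond at the carbon between the two acetal oxygens of 5 is cut back to the C–H bond of 2 (through aryllithium 3 and boronate 4), and 2 is the bis-acetal of 5-methoxyresorcinol 1. The acetals are chosen because they direct the metalation to the carbon between them.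

**Alternatives that were turned down**

Alternative 1: Here ring C is cut at C3–C4 and at C2=C3, and C3 with its methoxy group comes from the phosphorus ylide A3. Ring A enters as the salicyloyl chloride A2, whose phenol oxygen already carries ring B as an aroyl ester. In the forward key step A2 is acylated by A3 (a second equivalent serves as base), and the resulting acylphosphorane olefinates the neighbouring ester carbonyl to close the pyranone, giving the silyl ether A1. Desilylation then finishes the synthesis. In its favour, the oxidation level is right from the start, the prenyl ether can be in place before the key step, and the sequence is several steps shorter than the chosen one. On step and redox economy this alternative is clearly stronger. Against it, A2 requires a hexasubstituted benzoic acid, that is, a carboxyl carbon introduced at C4a between two oxygenated carbons, which is the operation the chosen route avoids. The acid chloride in A2 is flanked on both sides, the basic non-stabilized ylide A3 can also attack or transfer the ortho aroyl ester, and a Wittig reaction on an ester carbonyl through a hindered α-methoxy acylphosphorane is a slow step with little margin. The chosen route offers instead a ring A fragment without any carbon substituent, a ring closure whose site is dictated by the substitution pattern, and reactions of well-understood selectivity on both sides of a single catalytic risk.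

Alternative 2: C4 is taken from carbon monoxide A7 and both of its bonds, C4a–C4 and C4–C3, are cut, leading to the ring A aryl iodide A5 and the ring B α-methoxy ketone A6. The forward key step is a palladium-catalysed carbonylative α-arylation of A6 with A5 and A7, which gives the 2-methoxy-1,3-diketone A4 without closing a ring. Acid would then remove the acetals and cyclodehydrate A4 to compound 19 of the chosen route. It is attractive because three components are joined at once, both fragments are simple and the whole sequence is shorter and more convergent; on convergence it is the stronger plan. Against it, A5 is an electron-rich iodide with both ortho positions oxygenated, so oxidative addition, carbon monoxide insertion and coupling of the crowded acylpalladium with a tertiary α-methoxy enolate are all slowed. Direct arylation without carbon monoxide and O-acylation of the enolate then compete, and the product A4 is open to retro-Claisen cleavage by the base needed to make it. The alternative therefore forces an intermolecular bond at the most hindered carbon of ring A. The chosen route forms the bond to the same carbon, C4a, intramolecularly through a six-membered transition state and uses the high nucleophilicity of that position instead of fighting its congestion.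

Alternative 3: Ring A is built last onto a preformed 4-pyranone. The disconnection cuts C4a–C5 and traces the remaining ring A carbons to the 4-hydroxycyclobutenone A9, which carries the pyranone on its carbinol carbon. In the forward key step, thermolysis opens the four-membered ring to a vinylketene, which cyclizes onto the free pyranone carbon and tautomerizes to the 5,8-hydroquinone A8. Its strength is that the oxygen pattern of ring A is programmed by the cyclobutenone and no aromatic substitution is needed; on regiochemical certainty it is as strong as the chosen plan. Against it, A8 still needs both hydroquinone hydroxyls methylated, one of them hydrogen-bonded to the C4 carbonyl, on a nucleus that is easily oxidized to the quinone. The route to A9 needs a C-metalated 4-pyranone, itself an electrophile, and a benzyloxycyclobutenedione. The acetal on ring B must finally be removed with acid, which endangers the prenyl ether unless the end game is reordered. The chosen route gets the same regiochemical certainty from the blocked C8 position of a resorcinol-derived phenol and reaches the ring A pattern in fewer and more ordinary operations.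

Key step: step 9

Remark on the chemistry: the target is achiral; the stereocentres that appear in compounds 12 to 16 (C2, C3, C4, flavone numbering) are racemic and are erased in step 11, so no absolute or relative configuration has to be controlled.

**Step 1**
Reactants: 1 5-methoxyresorcinol (5-methoxybenzene-1,3-diol)
Product: 2 1-methoxy-3,5-bis(methoxymethoxy)benzene
Conditions: MOMCl (2.5 equiv), i-Pr2NEt, CH2Cl2, 0 °C to rt
Reagents that add atoms: chloromethyl methyl ether (MOMCl), COCCl
Why: Williamson-type O-alkylation of both phenols by the reactive α-chloro ether; the two acetals serve as directing groups for step 2.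

**Step 2**
Reactants: 2 1-methoxy-3,5-bis(methoxymethoxy)benzene
Product: 5 4-methoxy-2,6-bis(methoxymethoxy)phenol, via aryllithium 3 (not isolated), via dimethyl arylboronate 4 (not isolated)
Conditions: n-BuLi, THF, 0 °C; B(OMe)3, −78 °C to rt; 30% H2O2, aq. NaOH, 0 °C
Reagents that add atoms: hydrogen peroxide, OO
Why: Directed ortho-lithiation should take place at the carbon flanked by both acetal oxygens (cooperative chelation, most acidic C–H); borylation and oxidative aryl migration from boron to oxygen then convert the C–Li bond into the phenol.

**Step 3**
Reactants: 5 4-methoxy-2,6-bis(methoxymethoxy)phenol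
Product: 6 2,5-dimethoxy-1,3-bis(methoxymethoxy)benzene
Conditions: MeI, K2CO3, acetone, reflux
Reagents that add atoms: iodomethane, CI
Why: Williamson O-methylation of the only free phenol; the acetals are stable to base.

**Step 4**
Reactants: 6 2,5-dimethoxy-1,3-bis(methoxymethoxy)benzene
Product: 7 2,5-dimethoxybenzene-1,3-diol
Conditions: conc. HCl (cat.), MeOH, 50 °C
Reagents that add atoms: none
Why: Acid-catalysed acetal exchange with methanol releases both phenols; the aryl methyl ethers are untouched under these conditions.

**Step 5**
Reactants: 7 2,5-dimethoxybenzene-1,3-diol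
Product: 8 3-(benzyloxy)-2,5-dimethoxyphenol
Conditions: BnBr (0.9 equiv), K2CO3, DMF, rt; recovered 7 recycled
Reagents that add atoms: benzyl bromide, BrCc1ccccc1
Why: Williamson mono-etherification; the two hydroxyls of 7 are equivalent, so there is no regiochemical question. Substoichiometric halide limits double alkylation, and mono-ether, diol and bis-ether differ enough in polarity to be separated.

**Step 6**
Reactants: 9 vanillin (4-hydroxy-3-methoxybenzaldehyde)
Product: 10 4-formyl-2-methoxyphenyl 4-methylbenzenesulfonate
Conditions: TsCl, Et3N, DMAP (cat.), CH2Cl2, 0 °C to rt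
Reagents that add atoms: 4-methylbenzenesulfonyl chloride (TsCl), Cc1ccc(S(=O)(=O)Cl)cc1
Why: O-sulfonylation of the phenol; the sulfonate is the phenol mask for the whole route and the electron-withdrawing group that later suppresses benzylic ionization.

**Step 7**
Reactants: 10 4-formyl-2-methoxyphenyl 4-methylbenzenesulfonate; 11 ethynylmagnesium bromide
Product: 12 4-(1-hydroxyprop-2-yn-1-yl)-2-methoxyphenyl 4-methylbenzenesulfonate (racemic)
Conditions: THF, −20 to 0 °C; sat. aq. NH4Cl
Reagents that add atoms: none
Why: Grignard 1,2-addition to the aldehyde, which is far faster than attack at the sulfonate sulfur at low temperature. The new carbinol centre (the future C2) forms racemic, which is acceptable because it is erased in step 11.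

**Step 8**
Reactants: 8 3-(benzyloxy)-2,5-dimethoxyphenol; 12 4-(1-hydroxyprop-2-yn-1-yl)-2-methoxyphenyl 4-methylbenzenesulfonate (racemic)
Product: 13 4-{1-[3-(benzyloxy)-2,5-dimethoxyphenoxy]prop-2-yn-1-yl}-2-methoxyphenyl 4-methylbenzenesulfonate (racemic)
Conditions: PPh3, DIAD, toluene, 0 °C to rt
Reagents that add atoms: none
Why: Mitsunobu etherification: the phenol protonates the betaine and the phenoxide displaces the oxyphosphonium of the secondary propargylic alcohol. Inversion is without consequence at a racemic centre, and no free benzylic cation is needed.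

**Step 9**
Reactants: 13 4-{1-[3-(benzyloxy)-2,5-dimethoxyphenoxy]prop-2-yn-1-yl}-2-methoxyphenyl 4-methylbenzenesulfonate (racemic)
Product: 14 4-[7-(benzyloxy)-5,8-dimethoxy-2H-chromen-2-yl]-2-methoxyphenyl 4-methylbenzenesulfonate (racemic)
Conditions: Ph3PAuCl (5 mol%), AgSbF6 (5 mol%), CH2Cl2, 0 °C to rt
Reagents that add atoms: none
Why: Chloride abstraction from Ph3PAuCl by AgSbF6 gives a cationic monovalent gold species that coordinates the terminal alkyne of 13 and makes it electrophilic. C4a of ring A, activated by O1 and the C5 methoxy group (both ortho) and by the C7 benzyloxy group (para), attacks the alkyne terminus anti to gold in Friedel–Crafts fashion; rearomatization and protodeauration of the vinylgold intermediate release 14 and the catalyst. The closest known reaction type is the gold- or platinum-catalysed intramolecular hydroarylation of aryl propargyl ethers to 2H-chromenes. Ring C closes in the 6-endo-dig mode, forming the C4–C4a bond. No new stereocentre is formed; the racemic C2 centre is carried through unchanged. Two selectivities are needed: 6-endo over 5-exo closure, favoured by the short O1–C2 tether (a strained exo trajectory onto the internal carbon) and by the electron-withdrawing propargylic oxygen next to that carbon, and the site on ring A, which is fixed because C8 carries methoxy and C6 cannot be reached. Ionization of the benzylic, propargylic C2–O1 bond is held back by the sulfonate para to C2 on ring B.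

**Step 10**
Reactants: 14 4-[7-(benzyloxy)-5,8-dimethoxy-2H-chromen-2-yl]-2-methoxyphenyl 4-methylbenzenesulfonate (racemic)
Product: 15 rac-4-[(2R,3S,4S)-7-(benzyloxy)-3,4-dihydroxy-5,8-dimethoxy-3,4-dihydro-2H-chromen-2-yl]-2-methoxyphenyl 4-methylbenzenesulfonate (2,3-trans-3,4-cis)
Conditions: OsO4 (2 mol%), NMO, acetone/H2O, rt; aq. Na2SO3
Reagents that add atoms: osmium tetroxide, O=[Os](=O)(=O)=O; N-methylmorpholine N-oxide, C[N+]1([O-])CCOCC1; water, O
Why: Upjohn syn-dihydroxylation of the electron-rich cis-disubstituted C3=C4 alkene. The osmate ester should form on the face anti to the C2 aryl group, giving the 2,3-trans-3,4-cis diol; this selectivity is not critical because C2, C3 and C4 are all flattened in step 11.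

**Step 11**
Reactants: 15 rac-4-[(2R,3S,4S)-7-(benzyloxy)-3,4-dihydroxy-5,8-dimethoxy-3,4-dihydro-2H-chromen-2-yl]-2-methoxyphenyl 4-methylbenzenesulfonate
Product: 17 4-[7-(benzyloxy)-3-hydroxy-5,8-dimethoxy-4-oxo-4H-chromen-2-yl]-2-methoxyphenyl 4-methylbenzenesulfonate, via flavan-3,4-dione 16 (not isolated)
Conditions: IBX (3.5 equiv), DMSO, rt to 40 °C; then Et3N (cat.)
Reagents that add atoms: none
Why: IBX (2-iodoxybenzoic acid) oxidizes vicinal diols to 1,2-diketones without C–C cleavage. Dione 16 has an acidic C2–H (benzylic, next to O1 and to the C3 carbonyl) and should tautomerize to the 3-hydroxy-4-pyranone, driven by formation of the aromatic pyranone; all three stereocentres disappear.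

**Step 12**
Reactants: 17 4-[7-(benzyloxy)-3-hydroxy-5,8-dimethoxy-4-oxo-4H-chromen-2-yl]-2-methoxyphenyl 4-methylbenzenesulfonate
Product: 18 4-[7-(benzyloxy)-3,5,8-trimethoxy-4-oxo-4H-chromen-2-yl]-2-methoxyphenyl 4-methylbenzenesulfonate
Conditions: MeI, K2CO3, acetone, reflux
Reagents that add atoms: iodomethane, CI
Why: Williamson O-methylation of the flavonol hydroxyl, the only free hydroxyl in 17; the aryl sulfonate is stable to carbonate in acetone.

**Step 13**
Reactants: 18 4-[7-(benzyloxy)-3,5,8-trimethoxy-4-oxo-4H-chromen-2-yl]-2-methoxyphenyl 4-methylbenzenesulfonate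
Product: 19 4-(7-hydroxy-3,5,8-trimethoxy-4-oxo-4H-chromen-2-yl)-2-methoxyphenyl 4-methylbenzenesulfonate
Conditions: H2 (1 atm), 10% Pd/C, EtOAc/THF, rt
Reagents that add atoms: none
Why: Hydrogenolysis of the benzyl ether; the fully substituted pyranone double bond and the aryl sulfonate are inert under these mild conditions, and no Lewis acid touches the peri C5 methoxy group.

**Step 14**
Reactants: 19 4-(7-hydroxy-3,5,8-trimethoxy-4-oxo-4H-chromen-2-yl)-2-methoxyphenyl 4-methylbenzenesulfonate; 20 prenyl bromide (1-bromo-3-methylbut-2-ene)
Product: 21 2-methoxy-4-{3,5,8-trimethoxy-7-[(3-methylbut-2-en-1-yl)oxy]-4-oxo-4H-chromen-2-yl}phenyl 4-methylbenzenesulfonate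
Conditions: K2CO3, acetone, 50 °C
Reagents that add atoms: none
Why: Williamson O-alkylation of the acidic 7-hydroxyl, the only free phenol, with the allylic bromide; direct SN2 attack at the primary carbon gives the unrearranged prenyl ether.

**Step 15**
Reactants: 21 2-methoxy-4-{3,5,8-trimethoxy-7-[(3-methylbut-2-en-1-yl)oxy]-4-oxo-4H-chromen-2-yl}phenyl 4-methylbenzenesulfonate
Product: 22 2-(4-hydroxy-3-methoxyphenyl)-3,5,8-trimethoxy-7-[(3-methylbut-2-en-1-yl)oxy]-4H-chromen-4-one (the target)
Conditions: KOH (2 M aq.), 1,4-dioxane, 60 °C; then 1 M HCl to pH 6
Reagents that add atoms: none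
Why: Alkaline cleavage of the aryl sulfonate by hydroxide attack at sulfur, helped by the good leaving ability of the phenoxide conjugated to the pyranone. Hydroxide in an alcohol-free medium generates no alkyl sulfonate that could re-alkylate the phenoxide, and the prenyl ether is stable to base and to the near-neutral work-up.

**Compound list**

1 | 5-methoxyresorcinol (5-methoxybenzene-1,3-diol) | COc1cc(O)cc(O)c1 | starting material
2 | 1-methoxy-3,5-bis(methoxymethoxy)benzene | COCOc1cc(OC)cc(OCOC)c1 | intermediate
3 | [4-methoxy-2,6-bis(methoxymethoxy)phenyl]lithium | [Li]c1c(OCOC)cc(OC)cc1OCOC | intermediate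
4 | dimethyl [4-methoxy-2,6-bis(methoxymethoxy)phenyl]boronate | COCOc1cc(OC)cc(OCOC)c1B(OC)OC | intermediate
5 | 4-methoxy-2,6-bis(methoxymethoxy)phenol | COCOc1cc(OC)cc(OCOC)c1O | intermediate
6 | 2,5-dimethoxy-1,3-bis(methoxymethoxy)benzene | COCOc1cc(OC)cc(OCOC)c1OC | intermediate
7 | 2,5-dimethoxybenzene-1,3-diol | COc1cc(O)c(OC)c(O)c1 | intermediate
8 | 3-(benzyloxy)-2,5-dimethoxyphenol | COc1cc(O)c(OC)c(OCc2ccccc2)c1 | intermediate
9 | vanillin (4-hydroxy-3-methoxybenzaldehyde) | COc1cc(C=O)ccc1O | starting material
10 | 4-formyl-2-methoxyphenyl 4-methylbenzenesulfonate | COc1cc(C=O)ccc1OS(=O)(=O)c1ccc(C)cc1 | intermediate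
11 | ethynylmagnesium bromide | C#C[Mg]Br | starting material
12 | 4-(1-hydroxyprop-2-yn-1-yl)-2-methoxyphenyl 4-methylbenzenesulfonate (racemic) | C#CC(O)c1ccc(OS(=O)(=O)c2ccc(C)cc2)c(OC)c1 | intermediate
13 | 4-{1-[3-(benzyloxy)-2,5-dimethoxyphenoxy]prop-2-yn-1-yl}-2-methoxyphenyl 4-methylbenzenesulfonate (racemic) | C#CC(Oc1cc(OC)cc(OCc2ccccc2)c1OC)c1ccc(OS(=O)(=O)c2ccc(C)cc2)c(OC)c1 | intermediate
14 | 4-[7-(benzyloxy)-5,8-dimethoxy-2H-chromen-2-yl]-2-methoxyphenyl 4-methylbenzenesulfonate (racemic) | COc1cc(C2C=Cc3c(OC)cc(OCc4ccccc4)c(OC)c3O2)ccc1OS(=O)(=O)c1ccc(C)cc1 | intermediate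
15 | rac-4-[(2R,3S,4S)-7-(benzyloxy)-3,4-dihydroxy-5,8-dimethoxy-3,4-dihydro-2H-chromen-2-yl]-2-methoxyphenyl 4-methylbenzenesulfonate (one enantiomer drawn) | COc1cc([C@H]2Oc3c(OC)c(OCc4ccccc4)cc(OC)c3[C@H](O)[C@@H]2O)ccc1OS(=O)(=O)c1ccc(C)cc1 | intermediate
16 | 4-[7-(benzyloxy)-5,8-dimethoxy-3,4-dioxo-3,4-dihydro-2H-chromen-2-yl]-2-methoxyphenyl 4-methylbenzenesulfonate (racemic) | COc1cc(C2Oc3c(OC)c(OCc4ccccc4)cc(OC)c3C(=O)C2=O)ccc1OS(=O)(=O)c1ccc(C)cc1 | intermediate
17 | 4-[7-(benzyloxy)-3-hydroxy-5,8-dimethoxy-4-oxo-4H-chromen-2-yl]-2-methoxyphenyl 4-methylbenzenesulfonate | COc1cc(-c2oc3c(OC)c(OCc4ccccc4)cc(OC)c3c(=O)c2O)ccc1OS(=O)(=O)c1ccc(C)cc1 | intermediate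
18 | 4-[7-(benzyloxy)-3,5,8-trimethoxy-4-oxo-4H-chromen-2-yl]-2-methoxyphenyl 4-methylbenzenesulfonate | COc1cc(-c2oc3c(OC)c(OCc4ccccc4)cc(OC)c3c(=O)c2OC)ccc1OS(=O)(=O)c1ccc(C)cc1 | intermediate
19 | 4-(7-hydroxy-3,5,8-trimethoxy-4-oxo-4H-chromen-2-yl)-2-methoxyphenyl 4-methylbenzenesulfonate | COc1cc(-c2oc3c(OC)c(O)cc(OC)c3c(=O)c2OC)ccc1OS(=O)(=O)c1ccc(C)cc1 | intermediate
20 | prenyl bromide (1-bromo-3-methylbut-2-ene) | CC(C)=CCBr | starting material
21 | 2-methoxy-4-{3,5,8-trimethoxy-7-[(3-methylbut-2-en-1-yl)oxy]-4-oxo-4H-chromen-2-yl}phenyl 4-methylbenzenesulfonate | COc1cc(-c2oc3c(OC)c(OCC=C(C)C)cc(OC)c3c(=O)c2OC)ccc1OS(=O)(=O)c1ccc(C)cc1 | intermediate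
22 | 2-(4-hydroxy-3-methoxyphenyl)-3,5,8-trimethoxy-7-[(3-methylbut-2-en-1-yl)oxy]-4H-chromen-4-one (4'-hydroxy-3,5,8,3'-tetramethoxy-7-prenyloxyflavone) | COc1cc(-c2oc3c(OC)c(OCC=C(C)C)cc(OC)c3c(=O)c2OC)ccc1O | target

**Step count and risks**

Total step count: 15. Longest linear sequence: 13 steps (steps 1 to 5 and 8 to 15); the ring B branch (steps 6 and 7) joins at step 8.

Least certain steps:

Step 9 (key step). The most likely failure is ionization of the benzylic, propargylic C2–O1 bond by the cationic gold species or by traces of acid from the silver salt. That would lead to C-propargylation of the electron-rich ring or to cleavage back to the phenol. Closure in the 5-exo mode or hydration of the terminal alkyne are the other possibilities. The fallback replaces π-acid catalysis by a pericyclic cascade and sets out from 13. Heating in N,N-diethylaniline at about 190 °C should bring about an aromatic propargyl Claisen rearrangement to C4a; the shift to C8 is reversible because that carbon has no hydrogen to lose. Enolization then gives 4-{3-[4-(benzyloxy)-2-hydroxy-3,6-dimethoxyphenyl]propa-1,2-dien-1-yl}-2-methoxyphenyl 4-methylbenzenesulfonate F1, which is not isolated. A 1,5-hydrogen shift and oxa-6π electrocyclization follow, and the fallback comes back to the route at 14. No Lewis acid is present, and the cascade cannot give the five-membered ring.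

Step 2. Loss of regiocontrol in the deprotonation is the main risk: lithiation at a carbon between an acetal oxygen and the methoxy group would carry the wrong oxygen pattern forward. The fallback does not start from a numbered compound. It replaces 1 by commercial 2-methoxyresorcinol F2, in which the central oxygen is already in place, and introduces the other methoxy oxygen by sterically controlled C–H borylation. Bis-acetalization as in step 1 gives 2-methoxy-1,3-bis(methoxymethoxy)benzene F3. Borylation with B2pin2, [Ir(OMe)(cod)]2 and 4,4'-di-tert-butyl-2,2'-bipyridine should occur only at the one C–H that has no ortho substituent, giving 2-[4-methoxy-3,5-bis(methoxymethoxy)phenyl]-4,4,5,5-tetramethyl-1,3,2-dioxaborolane F4. Oxidation with H2O2 and NaOH gives 4-methoxy-3,5-bis(methoxymethoxy)phenol F5, and methylation as in step 3 comes back to the route at 6.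

Step 8. The hindered ortho-substituted phenoxide may displace the activated alcohol slowly, so that C-alkylation of the electron-rich phenol, SN2' attack to an allenyl ether or alkylation of the reduced azodicarboxylate compete. The fallback sets out from 12 and changes the mechanism to a copper-catalysed propargylic substitution. Acetylation (Ac2O, pyridine) gives 4-[1-(acetyloxy)prop-2-yn-1-yl]-2-methoxyphenyl 4-methylbenzenesulfonate F6. With Cu(MeCN)4PF6, a tridentate nitrogen ligand and i-Pr2NEt in CH2Cl2, this should form a copper allenylidene from the terminal alkyne, which phenol 8 attacks at the former carbinol carbon. The fallback comes back to the route at 13.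

Step 11. The oxidation may stall at the α-ketol stage, with the hydrogen-bonded C3 hydroxyl left unoxidized, or glycol cleavage of the C3–C4 bond may compete. The fallback sets out from 15 and does the two oxidations separately. DDQ in dioxane should abstract hydride at C4, which is benzylic to the trioxygenated ring A, and give rac-4-[(2R,3R)-7-(benzyloxy)-3-hydroxy-5,8-dimethoxy-4-oxo-3,4-dihydro-2H-chromen-2-yl]-2-methoxyphenyl 4-methylbenzenesulfonate F7. The classical dehydrogenation of a dihydroflavonol with I2 and KOAc in AcOH then comes back to the route at 17.

Step 15. Hydroxide may add at C2 of the pyranone, and ring opening followed by retro-Claisen fragmentation could then compete with S–O cleavage. The fallback sets out from 19 and cleaves the sulfonate there with aqueous KOH. The 7-phenoxide formed first makes the chromenone electron-rich and resistant to conjugate addition, so this gives 7-hydroxy-2-(4-hydroxy-3-methoxyphenyl)-3,5,8-trimethoxy-4H-chromen-4-one F8. Mono-alkylation with one equivalent of 20 and KHCO3 in DMF at rt should favour the more acidic 7-hydroxyl, with the 4'-ether and the bis-ether removed by chromatography, and comes back to the route at 22.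

**Further compounds**

F1 | step 9 | 4-{3-[4-(benzyloxy)-2-hydroxy-3,6-dimethoxyphenyl]propa-1,2-dien-1-yl}-2-methoxyphenyl 4-methylbenzenesulfonate (racemic, transient) | COc1cc(C=C=Cc2c(OC)cc(OCc3ccccc3)c(OC)c2O)ccc1OS(=O)(=O)c1ccc(C)cc1
F2 | step 2 | 2-methoxyresorcinol (2-methoxybenzene-1,3-diol) | COc1c(O)cccc1O
F3 | step 2 | 2-methoxy-1,3-bis(methoxymethoxy)benzene | COCOc1cccc(OCOC)c1OC
F4 | step 2 | 2-[4-methoxy-3,5-bis(methoxymethoxy)phenyl]-4,4,5,5-tetramethyl-1,3,2-dioxaborolane | COCOc1cc(B2OC(C)(C)C(C)(C)O2)cc(OCOC)c1OC
F5 | step 2 | 4-methoxy-3,5-bis(methoxymethoxy)phenol | COCOc1cc(O)cc(OCOC)c1OC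
F6 | step 8 | 4-[1-(acetyloxy)prop-2-yn-1-yl]-2-methoxyphenyl 4-methylbenzenesulfonate (racemic) | C#CC(OC(C)=O)c1ccc(OS(=O)(=O)c2ccc(C)cc2)c(OC)c1
F7 | step 11 | rac-4-[(2R,3R)-7-(benzyloxy)-3-hydroxy-5,8-dimethoxy-4-oxo-3,4-dihydro-2H-chromen-2-yl]-2-methoxyphenyl 4-methylbenzenesulfonate (one enantiomer drawn) | COc1cc([C@H]2Oc3c(OC)c(OCc4ccccc4)cc(OC)c3C(=O)[C@@H]2O)ccc1OS(=O)(=O)c1ccc(C)cc1
F8 | step 15 | 7-hydroxy-2-(4-hydroxy-3-methoxyphenyl)-3,5,8-trimethoxy-4H-chromen-4-one | COc1cc(-c2oc3c(OC)c(O)cc(OC)c3c(=O)c2OC)ccc1O
A1 | alternative 1 | 2-{4-[(tert-butyldimethylsilyl)oxy]-3-methoxyphenyl}-3,5,8-trimethoxy-7-[(3-methylbut-2-en-1-yl)oxy]-4H-chromen-4-one | COc1cc(-c2oc3c(OC)c(OCC=C(C)C)cc(OC)c3c(=O)c2OC)ccc1O[Si](C)(C)C(C)(C)C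
A2 | alternative 1 | 2-(chlorocarbonyl)-3,6-dimethoxy-5-[(3-methylbut-2-en-1-yl)oxy]phenyl 4-[(tert-butyldimethylsilyl)oxy]-3-methoxybenzoate | COc1cc(OCC=C(C)C)c(OC)c(OC(=O)c2ccc(O[Si](C)(C)C(C)(C)C)c(OC)c2)c1C(Cl)=O
A3 | alternative 1 | (methoxymethylidene)triphenylphosphorane | COC=P(c1ccccc1)(c1ccccc1)c1ccccc1
A4 | alternative 2 | 1-[3,6-dimethoxy-2,4-bis(methoxymethoxy)phenyl]-2-methoxy-3-[3-methoxy-4-(tosyloxy)phenyl]propane-1,3-dione (racemic, enolizable) | COCOc1cc(OC)c(C(=O)C(OC)C(=O)c2ccc(OS(=O)(=O)c3ccc(C)cc3)c(OC)c2)c(OCOC)c1OC
A5 | alternative 2 | 2-iodo-1,4-dimethoxy-3,5-bis(methoxymethoxy)benzene | COCOc1cc(OC)c(I)c(OCOC)c1OC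
A6 | alternative 2 | 2-methoxy-4-(methoxyacetyl)phenyl 4-methylbenzenesulfonate | COCC(=O)c1ccc(OS(=O)(=O)c2ccc(C)cc2)c(OC)c1
A7 | alternative 2 | carbon monoxide | [C-]#[O+]
A8 | alternative 3 | 7-(benzyloxy)-5,8-dihydroxy-3-methoxy-2-[3-methoxy-4-(methoxymethoxy)phenyl]-4H-chromen-4-one | COCOc1ccc(-c2oc3c(O)c(OCc4ccccc4)cc(O)c3c(=O)c2OC)cc1OC
A9 | alternative 3 | 3-(benzyloxy)-4-hydroxy-4-{5-methoxy-6-[3-methoxy-4-(methoxymethoxy)phenyl]-4-oxo-4H-pyran-2-yl}cyclobut-2-en-1-one (racemic) | O=C1C=C(OCc2ccccc2)C1(O)c1cc(=O)c(OC)c(-c2ccc(OCOC)c(OC)c2)o1
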